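**Retrosynthetic overview**

1. The allylic alcohol is traced back to a benzodioxine-6-carboxylate (ester → benzylic alcohol → tandem oxidation–Wittig → enoate → allylic alcohol), and the C2 methyl group to a CH2–S(O)-p-tolyl arm that Raney nickel turns into CH3.
2. Key disconnection: the C2–C3 bond of the dihydro-1,4-benzodioxine (methyl-bearing C2 to aryl-bearing C3). It is made by a photocatalytic hydrogen-atom-transfer 6-exo radical cyclization of an open-chain catechol bis-ether that carries a 3,4,5-trimethoxybenzyl ether on one oxygen and an enantiopure (Z)-2-(p-tolylsulfinyl)vinyl ether on the other; the sulfinyl group activates the acceptor, supplies the absolute configuration and is the traceless precursor of the methyl group.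
3. Enabling feature: the ArCH2–O hydrogens are both benzylic and alpha to oxygen (the weakest, most hydridic C–H of the precursor), and the two ether oxygens sit on adjacent carbons (C4 and C5) of the benzoate ring, which holds that methylene carbon 1,6 to the oxygen-bearing vinyl carbon so that the six-membered C–O–C(ar)=C(ar)–O–C ring can close.
4. The bis-ether comes from methyl 3,4-dihydroxy-5-methoxybenzoate by dianion benzylation at the oxygen meta to the ester and oxa-Michael addition of the remaining phenol to (S)-ethynyl p-tolyl sulfoxide (from menthyl p-toluenesulfinate and ethynyltrimethylsilane).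
5. Ring order: both benzene rings are bought; the only ring formed is the 1,4-dioxane ring, closed in the key step.

Key step: step 5

Remark on the chemistry (assumption): the sense of asymmetric induction in step 5 is taken from the allylic-strain model of (Z)-alkenyl sulfoxides (radical attack anti to p-tolyl), which assigns the (S)-sulfoxide to the (2R,3R) target; should the induction be opposite, the mirror-image sulfinate, (1R,2S,5R)-menthyl (S)-p-toluenesulfinate, also commercial, would be used in the same steps.

**Route**

Step 1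
Reactants: 1 (1S,2R,5S)-menthyl (R)-p-toluenesulfinate [(1S,2R,5S)-5-methyl-2-(propan-2-yl)cyclohexyl (R)-4-methylbenzenesulfinate]; 2 ethynyltrimethylsilane
Product: 4 (R)-trimethyl[(4-methylbenzenesulfinyl)ethynyl]silane, via (trimethylsilyl)ethynylmagnesium bromide 3 (not isolated)
Conditions: 2, EtMgBr (1.2 equiv), THF, 0 °C to rt; then 1, toluene, −20 to 0 °C; aq NH4Cl
Reagents that add atoms: none
Why: Andersen sulfoxide synthesis, in which the alkynyl Grignard reagent displaces menthoxide at sulfur by an SN2-type attack with clean inversion, so that the (R)-sulfinate gives a single sulfoxide enantiomer while the silyl cap prevents deprotonation of the alkyne.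

Step 2
Reactants: 4 (R)-trimethyl[(4-methylbenzenesulfinyl)ethynyl]silane
Product: 5 (S)-ethynyl p-tolyl sulfoxide [(S)-1-(ethynesulfinyl)-4-methylbenzene]
Conditions: n-Bu4NF (1.05 equiv), AcOH (1.1 equiv), THF, −78 °C
Reagents that add atoms: none
Why: Fluoride-induced protodesilylation of an alkynylsilane under acetic acid buffering frees the terminal alkyne without touching the sulfur stereocenter (the descriptor changes from R to S only because the substituent priorities change) and without adding a nucleophile to the activated triple bond.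

Step 3
Reactants: 6 methyl 3,4-dihydroxy-5-methoxybenzoate; 7 3,4,5-trimethoxybenzyl chloride [5-(chloromethyl)-1,2,3-trimethoxybenzene]
Product: 9 methyl 4-hydroxy-3-methoxy-5-[(3,4,5-trimethoxyphenyl)methoxy]benzoate, via disodium benzene-1,2-diolate 8 (not isolated)
Conditions: NaH (2.1 equiv), DMF, 0 °C; then 7 (1.0 equiv), 0 °C to rt; aq HCl
Reagents that add atoms: none
Why: Williamson etherification of a catechol dianion, in which the phenoxide meta to the ester is not conjugated with it and is less hindered, hence more nucleophilic, whereas the oxygen para to the ester (flanked by methoxy and the second oxygen) stays behind as the less reactive vinylogous carboxylate, so that one equivalent of the benzyl chloride should end up on the meta oxygen.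

Step 4
Reactants: 9 methyl 4-hydroxy-3-methoxy-5-[(3,4,5-trimethoxyphenyl)methoxy]benzoate; 5 (S)-ethynyl p-tolyl sulfoxide
Product: 10 methyl 3-methoxy-4-{[(Z)-2-[(S)-4-methylbenzenesulfinyl]ethenyl]oxy}-5-[(3,4,5-trimethoxyphenyl)methoxy]benzoate
Conditions: Cs2CO3 (20 mol%), THF, 0 °C
Reagents that add atoms: none
Why: Oxa-Michael addition of the phenoxide to the alkynyl sulfoxide, in which anti addition across the triple bond and protonation of the configurationally stable vinyl anion should give the (Z)-alkene kinetically, catalytic base at 0 °C limits equilibration to the (E)-isomer, and the sulfur stereocenter is not involved.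

Step 5
Reactants: 10 methyl 3-methoxy-4-{[(Z)-2-[(S)-4-methylbenzenesulfinyl]ethenyl]oxy}-5-[(3,4,5-trimethoxyphenyl)methoxy]benzoate
Product: 11 methyl (2S,3R)-8-methoxy-2-{[(S)-4-methylbenzenesulfinyl]methyl}-3-(3,4,5-trimethoxyphenyl)-2,3-dihydro-1,4-benzodioxine-6-carboxylate (ring substituents trans)
Conditions: (n-Bu4N)4[W10O32] (2 mol%), MeCN (0.01 M, degassed), 390 nm LEDs, rt
Reagents that add atoms: none
Why: Proposed new method: photoexcited [W10O32]4− abstracts a hydrogen atom from the ArCH2–O methylene of 10 (the only C–H that is both benzylic and alpha to oxygen), the nucleophilic benzylic radical adds to the oxygen-bearing carbon of the electron-poor (Z)-aryloxyvinyl sulfoxide and forms the C2–C3 bond, and the reduced cluster H+[W10O32]5− returns the hydrogen atom to the alpha-sulfinyl radical, so that 10 is isomerized to 11 with no reagent consumed. The closest known reaction types are the [W10O32]4−-photocatalyzed hydroalkylation (C–H Giese addition) of benzylic and alpha-oxy C–H bonds with vinyl sulfones or acrylates and the n-Bu3SnH-mediated cyclization of carbon radicals onto beta-alkoxyvinyl sulfoxides and beta-alkoxyacrylates that gives cyclic ethers; their combination on an aryloxyvinyl sulfoxide to close a 1,4-dioxane is what is new. The dioxane ring closes in the 6-exo-trig mode, favoured over 7-endo attack by the ring size and by the polarization of the push-pull alkene, whose oxygen-bearing carbon is the beta position of the vinyl sulfoxide. The configuration at C2 is controlled by the sulfinyl group: allylic 1,3-strain with the cis aryloxy group holds the sulfur lone pair in the plane of the C=C bond, the p-tolyl group covers one face and the radical enters from the S–O face, which for the (S)-sulfoxide leads to the required C2 configuration. The configuration at C3 is set relative to C2 in a half-chair transition state that keeps the trimethoxyphenyl group pseudo-equatorial and trans to the sulfinylmethyl arm, the arrangement that is also preferred thermodynamically. The step needs site selectivity in the hydrogen abstraction (secured by the uniquely weak and hydridic benzylic ether C–H), exo regioselectivity (secured as stated) and preservation of the (Z)-geometry until cyclization (secured by 390 nm light that only the tungstate absorbs and by the absence of a triplet sensitizer).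

Step 6
Reactants: 11 methyl (2S,3R)-8-methoxy-2-{[(S)-4-methylbenzenesulfinyl]methyl}-3-(3,4,5-trimethoxyphenyl)-2,3-dihydro-1,4-benzodioxine-6-carboxylate
Product: 12 methyl (2R,3R)-8-methoxy-2-methyl-3-(3,4,5-trimethoxyphenyl)-2,3-dihydro-1,4-benzodioxine-6-carboxylate
Conditions: Raney Ni (W-2, deactivated in acetone), EtOH–THF, rt
Reagents that add atoms: none
Why: Raney nickel hydrogenolysis cleaves both C–S bonds of the alkyl aryl sulfoxide and leaves a methyl group, as in the conversion of beta-hydroxy sulfoxides into methyl carbinols, no bond to either ring stereocenter is broken (the C2 descriptor changes from S to R only through the priority change), and the deactivated catalyst at room temperature should spare the benzylic C–O bond and the ester.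

Step 7
Reactants: 12 methyl (2R,3R)-8-methoxy-2-methyl-3-(3,4,5-trimethoxyphenyl)-2,3-dihydro-1,4-benzodioxine-6-carboxylate
Product: 13 [(2R,3R)-8-methoxy-2-methyl-3-(3,4,5-trimethoxyphenyl)-2,3-dihydro-1,4-benzodioxin-6-yl]methanol
Conditions: i-Bu2AlH (2.5 equiv), CH2Cl2, −78 to 0 °C; aq potassium sodium tartrate
Reagents that add atoms: none
Why: Hydride reduction of the aryl methyl ester to the benzylic alcohol with i-Bu2AlH, which leaves the aryl ethers and both stereocenters untouched.

Step 8
Reactants: 13 [(2R,3R)-8-methoxy-2-methyl-3-(3,4,5-trimethoxyphenyl)-2,3-dihydro-1,4-benzodioxin-6-yl]methanol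
Product: 15 ethyl (E)-3-[(2R,3R)-8-methoxy-2-methyl-3-(3,4,5-trimethoxyphenyl)-2,3-dihydro-1,4-benzodioxin-6-yl]prop-2-enoate, via benzodioxine-6-carbaldehyde 14 (not isolated)
Conditions: MnO2 (10 equiv), Ph3P=CHCO2Et (1.3 equiv), CH2Cl2, rt to 40 °C
Reagents that add atoms: ethyl (triphenylphosphoranylidene)acetate, CCOC(=O)C=P(c1ccccc1)(c1ccccc1)c1ccccc1
Why: Tandem oxidation–Wittig process, in which MnO2 oxidizes the electron-rich benzylic alcohol to the aldehyde and the stabilized ylide present in the flask converts it at once into the (E)-enoate by the usual thermodynamic preference of stabilized ylides.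

Step 9
Reactants: 15 ethyl (E)-3-[(2R,3R)-8-methoxy-2-methyl-3-(3,4,5-trimethoxyphenyl)-2,3-dihydro-1,4-benzodioxin-6-yl]prop-2-enoate
Product: 16 (E)-3-[(2R,3R)-8-methoxy-2-methyl-3-(3,4,5-trimethoxyphenyl)-2,3-dihydro-1,4-benzodioxin-6-yl]prop-2-en-1-ol (CNP0314511.1)
Conditions: i-Bu2AlH (2.5 equiv), CH2Cl2, −78 °C; aq potassium sodium tartrate
Reagents that add atoms: none
Why: 1,2-Reduction of the alpha,beta-unsaturated ester by i-Bu2AlH at low temperature should give the (E)-allylic alcohol without conjugate reduction, and the alkene geometry and both ring stereocenters are untouched.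

**Compound list**

1 | (1S,2R,5S)-menthyl (R)-p-toluenesulfinate | CC(C)[C@H]1CC[C@H](C)C[C@@H]1O[S@@](=O)c2ccc(C)cc2 | starting material
2 | ethynyltrimethylsilane | C#C[Si](C)(C)C | starting material
3 | (trimethylsilyl)ethynylmagnesium bromide | C[Si](C)(C)C#C[Mg]Br | intermediate
4 | (R)-trimethyl[(4-methylbenzenesulfinyl)ethynyl]silane | C[Si](C)(C)C#C[S@](=O)c1ccc(C)cc1 | intermediate
5 | (S)-ethynyl p-tolyl sulfoxide | C#C[S@](=O)c1ccc(C)cc1 | intermediate
6 | methyl 3,4-dihydroxy-5-methoxybenzoate | COC(=O)c1cc(O)c(O)c(OC)c1 | starting material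
7 | 3,4,5-trimethoxybenzyl chloride | COc1cc(CCl)cc(OC)c1OC | starting material
8 | disodium 3-methoxy-5-(methoxycarbonyl)benzene-1,2-diolate | COC(=O)c1cc([O-])c([O-])c(OC)c1.[Na+].[Na+] | intermediate
9 | methyl 4-hydroxy-3-methoxy-5-[(3,4,5-trimethoxyphenyl)methoxy]benzoate | COC(=O)c1cc(OC)c(O)c(OCc2cc(OC)c(OC)c(OC)c2)c1 | intermediate
10 | methyl 3-methoxy-4-{[(Z)-2-[(S)-4-methylbenzenesulfinyl]ethenyl]oxy}-5-[(3,4,5-trimethoxyphenyl)methoxy]benzoate | COC(=O)c1cc(OC)c(O/C=C\[S@](=O)c2ccc(C)cc2)c(OCc2cc(OC)c(OC)c(OC)c2)c1 | intermediate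
11 | methyl (2S,3R)-8-methoxy-2-{[(S)-4-methylbenzenesulfinyl]methyl}-3-(3,4,5-trimethoxyphenyl)-2,3-dihydro-1,4-benzodioxine-6-carboxylate | COc1cc([C@H]2Oc3cc(C(=O)OC)cc(OC)c3O[C@@H]2C[S@](=O)c4ccc(C)cc4)cc(OC)c1OC | intermediate
12 | methyl (2R,3R)-8-methoxy-2-methyl-3-(3,4,5-trimethoxyphenyl)-2,3-dihydro-1,4-benzodioxine-6-carboxylate | COc1cc([C@H]2Oc3cc(C(=O)OC)cc(OC)c3O[C@@H]2C)cc(OC)c1OC | intermediate
13 | [(2R,3R)-8-methoxy-2-methyl-3-(3,4,5-trimethoxyphenyl)-2,3-dihydro-1,4-benzodioxin-6-yl]methanol | COc1cc([C@H]2Oc3cc(CO)cc(OC)c3O[C@@H]2C)cc(OC)c1OC | intermediate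
14 | (2R,3R)-8-methoxy-2-methyl-3-(3,4,5-trimethoxyphenyl)-2,3-dihydro-1,4-benzodioxine-6-carbaldehyde | COc1cc([C@H]2Oc3cc(C=O)cc(OC)c3O[C@@H]2C)cc(OC)c1OC | intermediate
15 | ethyl (E)-3-[(2R,3R)-8-methoxy-2-methyl-3-(3,4,5-trimethoxyphenyl)-2,3-dihydro-1,4-benzodioxin-6-yl]prop-2-enoate | COc1cc([C@H]2Oc3cc(/C=C/C(=O)OCC)cc(OC)c3O[C@@H]2C)cc(OC)c1OC | intermediate
16 | (E)-3-[(2R,3R)-8-methoxy-2-methyl-3-(3,4,5-trimethoxyphenyl)-2,3-dihydro-1,4-benzodioxin-6-yl]prop-2-en-1-ol | COc1cc([C@H]2Oc3cc(/C=C/CO)cc(OC)c3O[C@@H]2C)cc(OC)c1OC | target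

**Step count and risks**

Total steps: 9. Longest linear sequence: 8 steps (steps 1, 2, 4, 5, 6, 7, 8, 9).

Steps most likely to fail:

1. Step 5 (Proposed new method). What may go wrong: hydrogen abstraction that is not confined to the ArCH2–O methylene, above all renewed abstraction of the benzylic methine hydrogen of the cyclized product with loss of configuration at C3 or ring opening by beta-scission, and light-induced loss of the (Z)-geometry before cyclization, which would erode the facial control at C2. Fallback (known chemistry; sets out from 6 and uses 5, comes back at 11): the radical is generated at a defined site by reductive decarboxylation of a redox-active ester instead of by C–H abstraction. Commercial 3,4,5-trimethoxyphenylacetic acid would be esterified (Boc2O, DMAP, t-BuOH) to tert-butyl 2-(3,4,5-trimethoxyphenyl)acetate F1 and brominated through its enolate (LiN(SiMe3)2, then NBS, THF, −78 °C) to racemic tert-butyl 2-bromo-2-(3,4,5-trimethoxyphenyl)acetate F2. Alkylation of the dianion 8 (made from 6 as in step 3) with F2 should give methyl 3-[2-tert-butoxy-2-oxo-1-(3,4,5-trimethoxyphenyl)ethoxy]-4-hydroxy-5-methoxybenzoate F3. Oxa-Michael addition to 5 as in step 4 should give methyl 3-[2-tert-butoxy-2-oxo-1-(3,4,5-trimethoxyphenyl)ethoxy]-5-methoxy-4-{[(Z)-2-[(S)-4-methylbenzenesulfinyl]ethenyl]oxy}benzoate F4. Acidolysis (CF3CO2H, CH2Cl2, 0 °C) should give 2-[3-methoxy-5-(methoxycarbonyl)-2-{[(Z)-2-[(S)-4-methylbenzenesulfinyl]ethenyl]oxy}phenoxy]-2-(3,4,5-trimethoxyphenyl)acetic acid F5, and coupling with N-hydroxyphthalimide (N,N'-diisopropylcarbodiimide, DMAP cat., CH2Cl2) should give 1,3-dioxoisoindolin-2-yl 2-[3-methoxy-5-(methoxycarbonyl)-2-{[(Z)-2-[(S)-4-methylbenzenesulfinyl]ethenyl]oxy}phenoxy]-2-(3,4,5-trimethoxyphenyl)acetate F6. Reductive decarboxylation of F6 (Ru(bpy)3(PF6)2 cat., Hantzsch ester, i-Pr2NEt, CH2Cl2, blue LEDs; a decarboxylative Giese cyclization) forms the same benzylic radical, both epimers of F6 converge on this one planar radical, and 6-exo cyclization with hydrogen transfer from the dihydropyridine should give 11 without any hydrogen-abstracting catalyst or sensitizer of high triplet energy.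

2. Step 4. What may go wrong: sluggish conjugate addition of the hindered, ester-deactivated phenoxide and base-mediated equilibration of the (Z)-adduct to the (E)-isomer by reversible addition–elimination. Fallback (sets out from 5 and uses 9, comes back at 10): the alkene geometry is fixed before the C–O bond is made. Anti-hydrobromination of 5 (LiBr, AcOH, MeCN, rt) should give (S)-1-{[(Z)-2-bromoethenyl]sulfinyl}-4-methylbenzene F7. Nucleophilic vinylic substitution of its bromide by the phenoxide of 9 (Cs2CO3, DMF, 0 °C), an addition–elimination that proceeds with retention of alkene geometry and is made irreversible by loss of bromide, should then deliver 10.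

3. Step 3. What may go wrong: loss of regiocontrol in the alkylation of the dianion (attack at the oxygen para to the ester, or double alkylation). Fallback (sets out from 6, comes back at 9): the two phenols are told apart by acidity instead of nucleophilicity in a protect–alkylate–deprotect sequence. The monoanion of 6 (Li2CO3, allyl bromide, DMF, 40 °C) is alkylated at the more acidic oxygen para to the ester to give methyl 3-hydroxy-5-methoxy-4-(prop-2-en-1-yloxy)benzoate F8. The remaining phenol is benzylated with 7 (K2CO3, DMF, 60 °C) to give methyl 3-methoxy-4-(prop-2-en-1-yloxy)-5-[(3,4,5-trimethoxyphenyl)methoxy]benzoate F9, and the allyl group is removed with Pd(PPh3)4 and morpholine (THF, rt) to give 9.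

Further compounds
F1 | step 5 | tert-butyl 2-(3,4,5-trimethoxyphenyl)acetate | COc1cc(CC(=O)OC(C)(C)C)cc(OC)c1OC
F2 | step 5 | tert-butyl 2-bromo-2-(3,4,5-trimethoxyphenyl)acetate (racemic) | COc1cc(C(Br)C(=O)OC(C)(C)C)cc(OC)c1OC
F3 | step 5 | methyl 3-[2-tert-butoxy-2-oxo-1-(3,4,5-trimethoxyphenyl)ethoxy]-4-hydroxy-5-methoxybenzoate (racemic) | COC(=O)c1cc(OC)c(O)c(OC(C(=O)OC(C)(C)C)c2cc(OC)c(OC)c(OC)c2)c1
F4 | step 5 | methyl 3-[2-tert-butoxy-2-oxo-1-(3,4,5-trimethoxyphenyl)ethoxy]-5-methoxy-4-{[(Z)-2-[(S)-4-methylbenzenesulfinyl]ethenyl]oxy}benzoate (both epimers at the benzylic carbon) | COC(=O)c1cc(OC)c(O/C=C\[S@](=O)c2ccc(C)cc2)c(OC(C(=O)OC(C)(C)C)c2cc(OC)c(OC)c(OC)c2)c1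
F5 | step 5 | 2-[3-methoxy-5-(methoxycarbonyl)-2-{[(Z)-2-[(S)-4-methylbenzenesulfinyl]ethenyl]oxy}phenoxy]-2-(3,4,5-trimethoxyphenyl)acetic acid (both epimers at the benzylic carbon) | COC(=O)c1cc(OC)c(O/C=C\[S@](=O)c2ccc(C)cc2)c(OC(C(=O)O)c2cc(OC)c(OC)c(OC)c2)c1
F6 | step 5 | 1,3-dioxoisoindolin-2-yl 2-[3-methoxy-5-(methoxycarbonyl)-2-{[(Z)-2-[(S)-4-methylbenzenesulfinyl]ethenyl]oxy}phenoxy]-2-(3,4,5-trimethoxyphenyl)acetate (both epimers at the benzylic carbon) | COC(=O)c1cc(OC)c(O/C=C\[S@](=O)c2ccc(C)cc2)c(OC(C(=O)ON2C(=O)c3ccccc3C2=O)c2cc(OC)c(OC)c(OC)c2)c1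
F7 | step 4 | (S)-1-{[(Z)-2-bromoethenyl]sulfinyl}-4-methylbenzene | Br/C=C\[S@](=O)c1ccc(C)cc1
F8 | step 3 | methyl 3-hydroxy-5-methoxy-4-(prop-2-en-1-yloxy)benzoate | COC(=O)c1cc(O)c(OCC=C)c(OC)c1
F9 | step 3 | methyl 3-methoxy-4-(prop-2-en-1-yloxy)-5-[(3,4,5-trimethoxyphenyl)methoxy]benzoate | COC(=O)c1cc(OC)c(OCC=C)c(OCc2cc(OC)c(OC)c(OC)c2)c1
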